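**Retrosynthetic overview**
1. The tertiary C–Br is made last from a tertiary chlorohydrin (OH to Br with retention); the chlorohydrin comes from an α-chloro cyclohexanone and a chloromethyl anion.
2. The α-chloro ketone comes from a 3-methyl-3-(E-chlorovinyl)-4-chlorocyclohexanone, whose chlorovinyl group is made from an aldehyde.
3. That keto aldehyde comes from a 2-methylcyclohept-2-en-1-ol by a chlorinative semipinacol ring contraction (the key step). It forms the ring C–C bond of the quaternary carbon, the adjacent C–Cl centre and the formyl group in one operation.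
4. The cycloheptenol comes from an acyclic dienol by ring-closing metathesis; the dienol comes from an asymmetric aldol of hex-5-en-2-one with methacrolein, the only reagent-controlled stereocentre.
5. Ring order: the seven-membered carbocycle is closed first and then contracted to the cyclohexane, the only ring of the target (the dioxolane is a protecting group).

Assumption: locants quoted in a step are those of the systematic name of the compound under discussion; both starting materials are taken as commercial.

**Route**

Step 1
Reactants: 1 hex-5-en-2-one; 2 2-methylprop-2-enal (methacrolein)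
Product: 5 (3R)-3-hydroxy-2-methylnona-1,8-dien-5-one, via boron enolate 3 (not isolated), via boron aldolate 4 (not isolated)
Conditions: (−)-Ipc2BCl, Et3N, Et2O, 0 °C; 2, −78 → −20 °C; H2O2, MeOH, pH 7 buffer
Reagents that add atoms: none
Why: Paterson boron aldol reaction, in which Ipc2BCl/Et3N enolises the methyl ketone on the CH3 side and the diisopinocampheylboron enolate adds to the Re face of the non-enolisable enal to set the (R)-carbinol (about 80% ee expected, to be raised by recrystallisation of 16 or of the target).

Step 2
Reactants: 5 (3R)-3-hydroxy-2-methylnona-1,8-dien-5-one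
Product: 6 (2R)-1-[2-(but-3-en-1-yl)-1,3-dioxolan-2-yl]-3-methylbut-3-en-2-ol
Conditions: HOCH2CH2OH, HC(OEt)3, PPTS (cat.), benzene, 40 °C
Reagents that add atoms: ethane-1,2-diol, OCCO
Why: Mild acid-catalysed ketalisation with orthoformate as water scavenger masks the ketone, so that the CH2 next to it keeps a normal migratory aptitude in step 4 and the β-hydroxy ketone cannot dehydrate, without touching the stereocentre.

Step 3
Reactants: 6 (2R)-1-[2-(but-3-en-1-yl)-1,3-dioxolan-2-yl]-3-methylbut-3-en-2-ol
Product: 7 (7R)-8-methyl-1,4-dioxaspiro[4.6]undec-8-en-7-ol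
Conditions: second-generation Grubbs catalyst RuCl2(=CHPh)(H2IMes)(PCy3) (5 mol %), CH2Cl2 (5 mM), 40 °C
Reagents that add atoms: none
Why: Ring-closing olefin metathesis between the 1,1-disubstituted and the monosubstituted alkene closes the cycloheptene with loss of ethene, tolerates the free allylic alcohol and leaves the carbinol centre unchanged.

Step 4
Reactants: 7 (7R)-8-methyl-1,4-dioxaspiro[4.6]undec-8-en-7-ol
Product: 9 (1S,2S)-2-chloro-1-methyl-5-oxocyclohexane-1-carbaldehyde, via ketal aldehyde 8 (not isolated)
Conditions: NCS (1.1 equiv), quinuclidine (10 mol %), CH2Cl2, −40 → 0 °C; then 1 M aq HCl, THF, 23 °C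
Reagents that add atoms: N-chlorosuccinimide, O=C1CCC(=O)N1Cl; water, O
Why: Proposed new method: a hydroxyl-directed chlorinative semipinacol ring contraction in which the N-chloroquinuclidinium succinimidate ion pair, hydrogen-bonded to the OH that A(1,2) strain with the vinylic methyl holds pseudoaxial, delivers Cl+ to C9 on the open alkene face syn to OH while the antiperiplanar ring carbon C6 shifts from C7 to C8 and the O–H is lost to give the aldehyde (the carbinol C–H lies in the alkene plane and cannot shift), so that (7R)-7 is relayed stereospecifically into the quaternary centre and the C–Cl centre with CHO and Cl cis before aqueous acid unmasks the ketone; the closest known reaction types are the halonium-induced semipinacol rearrangement of tertiary allylic alcohols and the Lewis-acid ring contraction of cyclic 2,3-epoxy alcohols.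

Step 5
Reactants: 9 (1S,2S)-2-chloro-1-methyl-5-oxocyclohexane-1-carbaldehyde
Product: 10 (3S,4S)-4-chloro-3-[(E)-2-chloroethenyl]-3-methylcyclohexan-1-one
Conditions: CrCl2 (6 equiv), CHCl3 (2 equiv), THF, 65 °C
Reagents that add atoms: chloroform, ClC(Cl)Cl
Why: Takai chloro-olefination, in which the gem-dichromium reagent formed from CHCl3 and divalent chromium reacts with the aldehyde in preference to the ketone and gives the E-chloroalkene, leaving the alkyl chloride and both stereocentres untouched.

Step 6
Reactants: 10 (3S,4S)-4-chloro-3-[(E)-2-chloroethenyl]-3-methylcyclohexan-1-one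
Product: 14 (2R,4S,5S)-2,4-dichloro-5-[(E)-2-chloroethenyl]-5-methylcyclohexan-1-one, via lithium enolate 11 (not isolated), via axial chloro ketone 12 (not isolated), via lithium chloroenolate 13 (not isolated)
Conditions: LiN(SiMe3)2 (1.05 equiv), THF, −78 °C; TsCl, −78 → −40 °C; LiN(SiMe3)2 (1.2 equiv), −78 °C; AcOH, −78 °C
Reagents that add atoms: p-toluenesulfonyl chloride, Cc1ccc(cc1)S(=O)(=O)Cl
Why: Kinetic enolate formation at C6 of 10 (remote from the quaternary carbon) and enolate chlorination with TsCl install the chlorine, after which re-enolisation and kinetic axial protonation, on the face opposite the axial chlorovinyl group of a chair that keeps the ring C–Cl and the methyl equatorial, leave the new chlorine equatorial and cis to the other C–Cl (2R).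

Step 7
Reactants: 14 (2R,4S,5S)-2,4-dichloro-5-[(E)-2-chloroethenyl]-5-methylcyclohexan-1-one
Product: 16 (1R,2R,4S,5S)-2,4-dichloro-1-(chloromethyl)-5-[(E)-2-chloroethenyl]-5-methylcyclohexan-1-ol, via lithium alkoxide 15 (not isolated)
Conditions: ICH2Cl (1.5 equiv), CH3Li·LiBr (1.4 equiv), THF, −78 °C; AcOH, −78 °C
Reagents that add atoms: chloroiodomethane, ClCI
Why: Carbonyl addition of chloromethyllithium generated in Barbier mode, in which the syn-axial chlorovinyl group blocks axial attack so that the carbenoid enters equatorially and gives the axial tertiary alcohol cis to the neighbouring C–Cl, the cold acidic quench preventing epoxide closure.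

Step 8
Reactants: 16 (1R,2R,4S,5S)-2,4-dichloro-1-(chloromethyl)-5-[(E)-2-chloroethenyl]-5-methylcyclohexan-1-ol
Product: 18 (1R,2R,4S,5S)-1-bromo-2,4-dichloro-1-(chloromethyl)-5-[(E)-2-chloroethenyl]-5-methylcyclohexane, via trimethylsilyl ether 17 (not isolated)
Conditions: Me3SiBr (3 equiv), CH2Cl2, −20 → 23 °C
Reagents that add atoms: bromotrimethylsilane, C[Si](C)(C)Br
Why: Deoxybromination of a tertiary alcohol with Me3SiBr, in which ionisation is assisted only by the chlorine of the CH2Cl group (the ring C–Cl is cis to the leaving group and cannot participate) and bromide opens the bridged ion at the tertiary carbon, giving overall retention and the axial bromide, which is also the more stable epimer.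

**Compound list**
1 | hex-5-en-2-one | CC(=O)CCC=C | starting material
2 | 2-methylprop-2-enal | CC(=C)C=O | starting material
3 | hexa-1,5-dien-2-yl diisopinocampheylborinate (boron enolate of 1) | C=C(CCC=C)OB([C@@H]1C[C@@H]2C[C@H]([C@H]1C)C2(C)C)[C@@H]1C[C@@H]2C[C@H]([C@H]1C)C2(C)C | intermediate
4 | diisopinocampheylborinate ester of 5 (boron aldolate) | C=C(C)[C@H](OB([C@@H]1C[C@@H]2C[C@H]([C@H]1C)C2(C)C)[C@@H]1C[C@@H]2C[C@H]([C@H]1C)C2(C)C)CC(=O)CCC=C | intermediate
5 | (3R)-3-hydroxy-2-methylnona-1,8-dien-5-one | C=C(C)[C@H](O)CC(=O)CCC=C | intermediate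
6 | (2R)-1-[2-(but-3-en-1-yl)-1,3-dioxolan-2-yl]-3-methylbut-3-en-2-ol | C=C(C)[C@H](O)CC1(CCC=C)OCCO1 | intermediate
7 | (7R)-8-methyl-1,4-dioxaspiro[4.6]undec-8-en-7-ol | CC1=CCCC2(OCCO2)C[C@H]1O | intermediate
8 | (7S,8S)-8-chloro-7-methyl-1,4-dioxaspiro[4.5]decane-7-carbaldehyde | C[C@@]1(C=O)CC2(OCCO2)CC[C@@H]1Cl | intermediate
9 | (1S,2S)-2-chloro-1-methyl-5-oxocyclohexane-1-carbaldehyde | C[C@@]1(C=O)CC(=O)CC[C@@H]1Cl | intermediate
10 | (3S,4S)-4-chloro-3-[(E)-2-chloroethenyl]-3-methylcyclohexan-1-one | C[C@@]1(/C=C/Cl)CC(=O)CC[C@@H]1Cl | intermediate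
11 | lithium enolate of 10 (C1–C6 enolate) | C[C@@]1(/C=C/Cl)CC([O-])=CC[C@@H]1Cl.[Li+] | intermediate
12 | (2S,4S,5S)-2,4-dichloro-5-[(E)-2-chloroethenyl]-5-methylcyclohexan-1-one (axial C2 chloride) | C[C@@]1(/C=C/Cl)CC(=O)[C@@H](Cl)C[C@@H]1Cl | intermediate
13 | lithium enolate of 12 and 14 (2-chloro enolate) | C[C@@]1(/C=C/Cl)CC([O-])=C(Cl)C[C@@H]1Cl.[Li+] | intermediate
14 | (2R,4S,5S)-2,4-dichloro-5-[(E)-2-chloroethenyl]-5-methylcyclohexan-1-one | C[C@@]1(/C=C/Cl)CC(=O)[C@H](Cl)C[C@@H]1Cl | intermediate
15 | lithium alkoxide of 16 | C[C@@]1(/C=C/Cl)C[C@@]([O-])(CCl)[C@H](Cl)C[C@@H]1Cl.[Li+] | intermediate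
16 | (1R,2R,4S,5S)-2,4-dichloro-1-(chloromethyl)-5-[(E)-2-chloroethenyl]-5-methylcyclohexan-1-ol | C[C@@]1(/C=C/Cl)C[C@@](O)(CCl)[C@H](Cl)C[C@@H]1Cl | intermediate
17 | trimethylsilyl ether of 16 | C[C@@]1(/C=C/Cl)C[C@@](O[Si](C)(C)C)(CCl)[C@H](Cl)C[C@@H]1Cl | intermediate
18 | (1R,2R,4S,5S)-1-bromo-2,4-dichloro-1-(chloromethyl)-5-[(E)-2-chloroethenyl]-5-methylcyclohexane | C[C@@]1(/C=C/Cl)C[C@@](Br)(CCl)[C@H](Cl)C[C@@H]1Cl | target

**Step count**
Total: 8 steps. Longest linear sequence: 8 steps (from 1 and 2).

**Steps most likely to fail, and fallbacks**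

Step 4 (the proposed new ring contraction). Possible failures are ene-type loss of a proton to an allylic chloride, oxidation of the carbinol to the enone, and capture of the cation by a ketal oxygen. The fallback sets out from 7 and comes back at 9, using oxygen as the electrophile and only known chemistry. VO(acac)2/t-BuOOH epoxidises 7 syn to the hydroxyl to give the cis-epoxy alcohol F1. BF3·OEt2 (CH2Cl2, −78 °C) then triggers the semipinacol ring contraction of this 2,3-epoxy alcohol to the cis-β-hydroxy aldehyde F2, with the same antiperiplanar ring-bond shift. The secondary alcohol is neopentylic and closed to SN2, so it is converted with retention through its chlorosulfite F3 (SOCl2, then catalytic TiCl4, internal return). This gives 8, and the aqueous acid of step 4 delivers 9.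

Step 8 (tertiary bromide). The alcohol carries two β-chlorines, so ionisation may be slow, and elimination or chloride/bromide scrambling may compete. The fallback sets out from 16 and comes back at 18; it moves the leaving group to the primary carbon so that ionisation is easy and the chlorine shift is used on purpose. K2CO3/MeOH closes 16 to the spiro-epoxide F5. Anhydrous HCl in Et2O opens it at the tertiary carbon with inversion to the tertiary chloride primary alcohol F6 (attack at CH2 only returns 16). Tf2O/2,6-di-tert-butylpyridine (CH2Cl2, −78 °C) gives the primary triflate F7. The tertiary chlorine of F7 displaces triflate intramolecularly, and Bu4NBr opens the bridged ion at the tertiary carbon with a second inversion, giving 18. The remaining risk is direct SN2 at the neopentyl-type triflate, which would give the bromomethyl isomer.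

Step 6 (C2 chloride). Proton exchange or dichlorination may occur during chlorination, and the kinetic protonation may not be selective enough. The fallback sets out from 10 and comes back at 14; it sets C2 by inversion instead of by protonation. PhNMe3Br3 in THF brominates 10 on the unhindered side and gives, under both kinetic (axial attack) and thermodynamic control, the axial bromo ketone F4 with bromine trans to the ring C–Cl. LiCl (1.5 equiv) in DMF at 0 °C then displaces the activated α-bromide by SN2 with inversion to give 14; the reaction is stopped before chloride–chloride exchange can epimerise the product.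

**Further compounds**
F1 | step 4 | (7R)-8,9-epoxy-8-methyl-1,4-dioxaspiro[4.6]undecan-7-ol (epoxide cis to OH) | C[C@]12O[C@H]1CCC3(OCCO3)C[C@H]2O
F2 | step 4 | (7R,8S)-8-hydroxy-7-methyl-1,4-dioxaspiro[4.5]decane-7-carbaldehyde | C[C@@]1(C=O)CC2(OCCO2)CC[C@@H]1O
F3 | step 4 | (7R,8S)-7-formyl-7-methyl-1,4-dioxaspiro[4.5]decan-8-yl chlorosulfite | C[C@@]1(C=O)CC2(OCCO2)CC[C@@H]1OS(Cl)=O
F4 | step 6 | (2S,4S,5S)-2-bromo-4-chloro-5-[(E)-2-chloroethenyl]-5-methylcyclohexan-1-one | C[C@@]1(/C=C/Cl)CC(=O)[C@@H](Br)C[C@@H]1Cl
F5 | step 8 | (3R,4R,6S,7S)-4,6-dichloro-7-[(E)-2-chloroethenyl]-7-methyl-1-oxaspiro[2.5]octane | C[C@@]1(/C=C/Cl)C[C@@]2(CO2)[C@H](Cl)C[C@@H]1Cl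
F6 | step 8 | [(1S,2R,4S,5S)-1,2,4-trichloro-5-[(E)-2-chloroethenyl]-5-methylcyclohexyl]methanol | C[C@@]1(/C=C/Cl)C[C@](Cl)(CO)[C@H](Cl)C[C@@H]1Cl
F7 | step 8 | [(1S,2R,4S,5S)-1,2,4-trichloro-5-[(E)-2-chloroethenyl]-5-methylcyclohexyl]methyl trifluoromethanesulfonate | C[C@@]1(/C=C/Cl)C[C@](Cl)(COS(=O)(=O)C(F)(F)F)[C@H](Cl)C[C@@H]1Cl
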